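**Plan**

- Cuts, in retrosynthetic order: the O6–acyl bond; C14=C15 and C12=C13 (two Wittig olefinations) back to the C12 carbonyl of an 8α,12-γ-lactone; the C5–H/C6–O pair back to a C5=C6 alkene and then a C5 tertiary alcohol; C5–C6 and C8–C9 of ring B together; C9=C11 (Wittig); the C9 arm on C10.
- Forward: ring A is bought as 2,2,6-trimethylcyclohexanone; C10 is made quaternary by catalytic allylation; the arm is trimmed to a C9=C11–C12 enoate; ring B and the lactone ring close in one operation; then C5=C6 alkene, hydroboration, lactol, diene, angelate.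
- Enabling feature: in ring B, C6–C7–C8(–C17) is a 3-oxobutyl unit (but-3-en-2-one) lying between C5 and C9. C5 (the ring-A ketone carbon) and C8 can both be ketyl carbons, C6 and C9 both acceptor alkene carbons, and O8 is γ to C12, so the second coupling ends in the 8α,12-lactone. The oxygen first placed on C5 is moved to C6 by dehydration and hydroboration.
- Stereochemistry: C10 from the Pd/(R)-t-Bu-PHOX allylation (the only catalyst-set centre); C8 and C9 relayed from C10 in the key step; C5 and C6 set together by α-face hydroboration; 12E from a stabilised ylide; the Z ester is bought as angelic acid.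

Key step: step 6

Remark: the SMILES is read as (5S,6S,8R,9R,10S), 12E, with a (Z)-2-methylbut-2-enoate on O6; labdane numbering is used for atoms (C17 on C8, C18/C19 on C4, C20 on C10).

**Route**

Step 1
Reactants: 1 2,2,6-trimethylcyclohexanone; 2 allyl chloroformate
Product: 3 allyl 2,6,6-trimethylcyclohex-1-en-1-yl carbonate
Conditions: KN(SiMe3)2, THF, 0 °C; then 2, −78 °C to 0 °C
Reagents that add atoms: none
Why: Deprotonation of 1 is possible only at C6, and the hindered potassium enolate should be acylated on oxygen by the chloroformate (enolate O-acylation), which also erases the stereocentre of racemic 1.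

Step 2
Reactants: 3 allyl 2,6,6-trimethylcyclohex-1-en-1-yl carbonate
Product: 4 (R)-2,2,6-trimethyl-6-(prop-2-enyl)cyclohexanone
Conditions: Pd2(dba)3 (2.5 mol%), (R)-t-Bu-PHOX (6 mol%), THF, 25 °C
Reagents that add atoms: none
Why: Decarboxylative asymmetric allylic alkylation (Tsuji allylation): zerovalent palladium ionises the allyl carbonate, CO2 is lost and the π-allylpalladium enolate recombines at carbon inside the pocket of the (R)-PHOX ligand, which should set the (R) α-quaternary centre that becomes C10, following the established ligand–product correlation for α-quaternary cyclohexanones.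

Step 3
Reactants: 4 (R)-2,2,6-trimethyl-6-(prop-2-enyl)cyclohexanone
Product: 5 (R)-2,2,6-trimethyl-6-[(E)-prop-1-enyl]cyclohexanone
Conditions: RuHCl(CO)(PPh3)3 (2 mol%), toluene, 80 °C
Reagents that add atoms: none
Why: Ruthenium hydride alkene isomerisation (hydrometalation then β-hydride elimination) should move the double bond one position to the more substituted E-propenyl group and cannot go further because C10 is quaternary.

Step 4
Reactants: 5 (R)-2,2,6-trimethyl-6-[(E)-prop-1-enyl]cyclohexanone
Product: 7 (R)-1,3,3-trimethyl-2-oxocyclohexane-1-carbaldehyde, via ozonide 6 (not isolated)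
Conditions: O3, CH2Cl2/MeOH, −78 °C; then Me2S, −78 °C to rt
Reagents that add atoms: ozone, [O-][O+]=O
Why: Ozonolysis with reductive work-up should cleave the propenyl group to the C9 aldehyde while the non-enolisable ketone and the quaternary C10 are untouched.

Step 5
Reactants: 7 (R)-1,3,3-trimethyl-2-oxocyclohexane-1-carbaldehyde; 8 ethyl (triphenylphosphoranylidene)acetate
Product: 9 ethyl (2E)-3-[(1R)-1,3,3-trimethyl-2-oxocyclohexyl]prop-2-enoate
Conditions: toluene, 80 °C
Reagents that add atoms: none
Why: Wittig olefination with a stabilised ylide should react only at the aldehyde (the doubly flanked ketone is inert) and give the E enoate C9=C11–C12.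

Step 6
Reactants: 9 ethyl (2E)-3-[(1R)-1,3,3-trimethyl-2-oxocyclohexyl]prop-2-enoate; 10 but-3-en-2-one
Product: 12 5α-hydroxy-13,14,15,16-tetranorlabdan-12,8α-olide, via hydroxy ketone 11 (not isolated)
Conditions: 9, 10 (1.5 equiv) and t-BuOH (3 equiv) added over 2 h to SmI2 (5 equiv), HMPA (8 equiv), THF, −78 °C; then 0 °C; aq. NH4Cl
Reagents that add atoms: none
Why: Proposed new method: SmI2 should reduce the hindered C5 ketone of 9 to a samarium ketyl that cannot pinacolise and that adds through C5 to the unsubstituted terminus C6 of 10 (bond C5–C6); t-BuOH protonates the samarium enolate to hydroxy ketone 11, whose new C8 carbonyl is then the most easily reduced group left, and its ketyl attacks C9 of the enoate (bond C8–C9), after which the C8 alkoxide acylates on C12 with loss of ethanol. The closest known reaction types are the SmI2 reductive coupling of ketones with acrylates to γ-lactones and sequenced SmI2 ketyl–olefin cyclisations; new is an enone that serves first as radical acceptor and then as ketyl donor, so that a ketone and a 3-oxobutyl unit close a six-membered carbocycle. Ring B closes by 6-exo-trig radical cyclisation of the C8 ketyl onto C9, and the γ-lactone by 5-exo-trig attack of O8 on the C12 ester. C5 (temporary) should arise by axial attack on the ketyl anti to the axial groups on C4 and C10, which places C6 cis to the C10 methyl; C8 and C9 then follow from a chair transition state relayed from C10, with the C10 methyl axial and the samarium alkoxide on C8 and the enoate on C9 both equatorial, giving 8α-O, 8β-CH3, 9β-CH2 and hence the trans-fused lactone. The step needs cross-coupling to outrun reduction or dimerisation of 10 and conjugate reduction of the enoate: the C5 ketyl has no feasible closure onto its own enoate (three- or four-membered ring), the enoate β-carbon is neopentyl and slow to couple intermolecularly, and 10 is kept at low concentration by slow addition. The C5 carbinol is removed in step 7, so only its configuration relative to C10 during ring closure matters.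

Step 7
Reactants: 12 5α-hydroxy-13,14,15,16-tetranorlabdan-12,8α-olide
Product: 13 13,14,15,16-tetranorlabd-5-en-12,8α-olide
Conditions: SOCl2, pyridine, CH2Cl2, −20 to 0 °C
Reagents that add atoms: none
Why: The tertiary C5 alcohol has β-hydrogens only on C6 because C4 and C10 are quaternary, so chlorosulfite formation and pyridine-mediated E2 elimination can give only the C5=C6 alkene, and the cold basic medium should suppress cationic methyl shifts.

Step 8
Reactants: 13 13,14,15,16-tetranorlabd-5-en-12,8α-olide
Product: 15 6α-hydroxy-13,14,15,16-tetranor-5α-labdan-12,8α-olide, via alkylborane 14 (not isolated)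
Conditions: BH3·THF, THF, 0 °C to rt; then H2O2, NaOH, 0 °C; dilute HCl work-up
Reagents that add atoms: borane–tetrahydrofuran, B.C1CCOC1 (boron stays only in 14); hydrogen peroxide, OO
Why: Hydroboration–oxidation: boron adds to the less substituted C6 and hydrogen to C5 in a syn addition from the α face, the β face being blocked by the axial methyl groups on C4, C8 and C10, so 5α-H and 6α-OH are set together and the C–B bond is oxidised with retention.

Step 9
Reactants: 15 6α-hydroxy-13,14,15,16-tetranor-5α-labdan-12,8α-olide
Product: 16 8α,12-epoxy-13,14,15,16-tetranor-5α-labdane-6α,12-diol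
Conditions: i-Bu2AlH (3 equiv), CH2Cl2, −78 °C; aq. potassium sodium tartrate
Reagents that add atoms: none
Why: Partial reduction of the γ-lactone with i-Bu2AlH at low temperature should stop at the aluminium hemiacetal, which gives the lactol on work-up; the free alcohol only consumes one equivalent of hydride.

Step 10
Reactants: 16 8α,12-epoxy-13,14,15,16-tetranor-5α-labdane-6α,12-diol; 17 2-(triphenylphosphoranylidene)propanal
Product: 18 (12E)-6α,8α-dihydroxy-15-norlabd-12-en-14-al
Conditions: 17 (2 equiv), toluene, 80 °C
Reagents that add atoms: none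
Why: Wittig olefination of the hydroxy aldehyde in equilibrium with the lactol by a stabilised, non-basic ylide should give the E trisubstituted enal (C12=C13) without touching the free alcohols.

Step 11
Reactants: 18 (12E)-6α,8α-dihydroxy-15-norlabd-12-en-14-al; 19 methyltriphenylphosphonium bromide
Product: 20 (12E)-labda-12,14-diene-6α,8α-diol
Conditions: 19, NaN(SiMe3)2, THF, 0 °C; then 18, −78 °C to rt
Reagents that add atoms: none
Why: Wittig methylenation of the enal carbonyl should give the terminal C14=C15 alkene; the ylide adds 1,2 and is too weak a base to form the C8 alkoxide, so conjugate addition of O8 is avoided and the 12E geometry is kept.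

Step 12
Reactants: 20 (12E)-labda-12,14-diene-6α,8α-diol; 21 angelic acid
Product: 22 (12E)-8α-hydroxylabda-12,14-dien-6α-yl (2Z)-2-methylbut-2-enoate
Conditions: 21, 2,4,6-trichlorobenzoyl chloride, Et3N, toluene, rt; then 20, 80 °C
Reagents that add atoms: none
Why: Yamaguchi esterification through the mixed anhydride should acylate the secondary 6α-hydroxyl selectively (the tertiary C8 hydroxyl is inert), and the absence of a nucleophilic catalyst limits isomerisation of the Z double bond of the angelate.

**Compound list**

1 | 2,2,6-trimethylcyclohexanone (racemic) | CC1CCCC(C)(C)C1=O | starting material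
2 | allyl chloroformate | C=CCOC(=O)Cl | starting material
3 | allyl 2,6,6-trimethylcyclohex-1-en-1-yl carbonate | C=CCOC(=O)OC1=C(C)CCCC1(C)C | intermediate
4 | (R)-2,2,6-trimethyl-6-(prop-2-enyl)cyclohexanone | C=CC[C@@]1(C)CCCC(C)(C)C1=O | intermediate
5 | (R)-2,2,6-trimethyl-6-[(E)-prop-1-enyl]cyclohexanone | C/C=C/[C@@]1(C)CCCC(C)(C)C1=O | intermediate
6 | ozonide (1,2,4-trioxolane) of 5 | CC1OOC(O1)[C@@]1(C)CCCC(C)(C)C1=O | intermediate (not isolated)
7 | (R)-1,3,3-trimethyl-2-oxocyclohexane-1-carbaldehyde | O=C[C@@]1(C)CCCC(C)(C)C1=O | intermediate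
8 | ethyl (triphenylphosphoranylidene)acetate | CCOC(=O)C=P(c1ccccc1)(c1ccccc1)c1ccccc1 | starting material
9 | ethyl (2E)-3-[(1R)-1,3,3-trimethyl-2-oxocyclohexyl]prop-2-enoate | CCOC(=O)/C=C/[C@@]1(C)CCCC(C)(C)C1=O | intermediate
10 | but-3-en-2-one (methyl vinyl ketone) | CC(=O)C=C | starting material
11 | ethyl (2E)-3-[(1R,2R)-2-hydroxy-1,3,3-trimethyl-2-(3-oxobutyl)cyclohexyl]prop-2-enoate (in the flask as its samarium alkoxide) | CCOC(=O)/C=C/[C@@]1(C)CCCC(C)(C)[C@]1(O)CCC(C)=O | intermediate (not isolated)
12 | 5α-hydroxy-13,14,15,16-tetranorlabdan-12,8α-olide (trans-fused γ-lactone, 8β-CH3, 10β-CH3; expected C5 epimer drawn) | O=C1C[C@@H]2[C@@]3(C)CCCC(C)(C)[C@]3(O)CC[C@@]2(C)O1 | intermediate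
13 | 13,14,15,16-tetranorlabd-5-en-12,8α-olide | O=C1C[C@@H]2[C@@]3(C)CCCC(C)(C)C3=CC[C@@]2(C)O1 | intermediate
14 | 6α-boryl-13,14,15,16-tetranor-5α-labdan-12,8α-olide (written as the monoalkylborane) | O=C1C[C@@H]2[C@@]3(C)CCCC(C)(C)[C@@H]3[C@@H](B)C[C@@]2(C)O1 | intermediate (not isolated)
15 | 6α-hydroxy-13,14,15,16-tetranor-5α-labdan-12,8α-olide (6α-hydroxysclareolide) | O=C1C[C@@H]2[C@@]3(C)CCCC(C)(C)[C@@H]3[C@@H](O)C[C@@]2(C)O1 | intermediate
16 | 8α,12-epoxy-13,14,15,16-tetranor-5α-labdane-6α,12-diol (lactol, both C12 epimers) | OC1C[C@@H]2[C@@]3(C)CCCC(C)(C)[C@@H]3[C@@H](O)C[C@@]2(C)O1 | intermediate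
17 | 2-(triphenylphosphoranylidene)propanal | CC(C=O)=P(c1ccccc1)(c1ccccc1)c1ccccc1 | starting material
18 | (12E)-6α,8α-dihydroxy-15-norlabd-12-en-14-al | O=C/C(C)=C/C[C@@H]1[C@@]2(C)CCCC(C)(C)[C@@H]2[C@@H](O)C[C@@]1(C)O | intermediate
19 | methyltriphenylphosphonium bromide | C[P+](c1ccccc1)(c1ccccc1)c1ccccc1.[Br-] | starting material
20 | (12E)-labda-12,14-diene-6α,8α-diol | C=C/C(C)=C/C[C@@H]1[C@@]2(C)CCCC(C)(C)[C@@H]2[C@@H](O)C[C@@]1(C)O | intermediate
21 | angelic acid, (2Z)-2-methylbut-2-enoic acid | C/C=C(/C)C(=O)O | starting material
22 | (12E)-8α-hydroxylabda-12,14-dien-6α-yl (2Z)-2-methylbut-2-enoate | C=C/C(C)=C/C[C@@H]1[C@@]2(C)CCCC(C)(C)[C@@H]2[C@@H](OC(=O)/C(C)=C\C)C[C@@]1(C)O | target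

**Summary and risks**

Total step count: 12. Longest linear sequence: 12 steps (1 to 22).

Steps most likely to fail:

1. Step 6. The cross-coupling may lose to reduction and hydrodimerisation of 10 or to conjugate reduction of the enoate before the hindered C5 ketyl couples; the samarium enolate may add to the enoate instead of being protonated; facial control at C5 or at C8 may be poor. The fallback uses known reaction types only, sets out from 5 and returns at 12. The ketone of 5 is treated with the organocerium reagent made from 2-(2-bromoethyl)-2-methyl-1,3-dioxolane (Mg, then CeCl3, THF, −78 °C), a polar 1,2-addition that forms C5–C6 and gives the tertiary alcohol F1. Ozonolysis of the propenyl group (O3, then Me2S) gives the hydroxy aldehyde F2, and Wittig reaction with 8 gives the hydroxy enoate ketal F3. Pyridinium p-toluenesulfonate in wet acetone frees the methyl ketone to give 11, now isolated. SmI2, HMPA and t-BuOH in THF at −78 °C then close C8–C9 by the known intramolecular ketyl–olefin cyclisation and lactonise to 12.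

2. Step 8. Borane may reduce the lactone in competition with the hindered alkene, or attack may occur in part on the β face. The fallback sets out from 13 and returns at 15. The C5=C6 alkene is epoxidised from the α face (mCPBA, NaHCO3, CH2Cl2) to the 5α,6α-epoxide F4. BF3·OEt2 promotes the epoxide-to-ketone rearrangement (hydride shift from C6), and equilibration with NaOMe in MeOH should give the trans-fused 6-ketone F5. Reduction with SmI2 and H2O in THF is expected to give the equatorial 6α-alcohol 15 and leave the five-membered lactone intact.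

3. Step 12. The angelate may isomerise to the E (tiglate) ester during activation, or acylation of the hindered 6α-hydroxyl may be slow. The fallback sets out from 20 and returns at 22. The secondary alcohol is esterified with 2-[bis(2,2,2-trifluoroethoxy)phosphoryl]propanoic acid (DCC, DMAP, CH2Cl2) to give the phosphonate ester F6. A Z-selective Still–Gennari olefination with acetaldehyde (KN(SiMe3)2, 18-crown-6, THF, −78 °C) then builds the (Z)-2-methylbut-2-enoate in place and gives 22.

Further compounds
F1 | step 6 | 2,2,6-trimethyl-1-[2-(2-methyl-1,3-dioxolan-2-yl)ethyl]-6-[(E)-prop-1-enyl]cyclohexan-1-ol (6R, carbinol carbon as in 11) | C/C=C/[C@@]1(C)CCCC(C)(C)[C@]1(O)CCC1(C)OCCO1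
F2 | step 6 | 2-hydroxy-1,3,3-trimethyl-2-[2-(2-methyl-1,3-dioxolan-2-yl)ethyl]cyclohexane-1-carbaldehyde (configuration as in F1) | O=C[C@@]1(C)CCCC(C)(C)[C@]1(O)CCC1(C)OCCO1
F3 | step 6 | ethyl (2E)-3-{2-hydroxy-1,3,3-trimethyl-2-[2-(2-methyl-1,3-dioxolan-2-yl)ethyl]cyclohexyl}prop-2-enoate (ethylene ketal of 11) | CCOC(=O)/C=C/[C@@]1(C)CCCC(C)(C)[C@]1(O)CCC1(C)OCCO1
F4 | step 8 | 5α,6α-epoxy-13,14,15,16-tetranorlabdan-12,8α-olide | O=C1C[C@@H]2[C@@]3(C)CCCC(C)(C)[C@@]34O[C@H]4C[C@@]2(C)O1
F5 | step 8 | 6-oxo-13,14,15,16-tetranor-5α-labdan-12,8α-olide | O=C1C[C@@H]2[C@@]3(C)CCCC(C)(C)[C@@H]3C(=O)C[C@@]2(C)O1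
F6 | step 12 | (12E)-8α-hydroxylabda-12,14-dien-6α-yl 2-[bis(2,2,2-trifluoroethoxy)phosphoryl]propanoate | C=C/C(C)=C/C[C@@H]1[C@@]2(C)CCCC(C)(C)[C@@H]2[C@@H](OC(=O)C(C)P(=O)(OCC(F)(F)F)OCC(F)(F)F)C[C@@]1(C)O
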